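In a one-step world, target decaying at first order has a half-life of 3.5 h, short against the run of 20 h. This flask has more steps, so we follow the rate of that decay through them.

starting material 20 mM; reagent in the second phase 1.30 equiv; time 20 h; volume of the second phase over the first 1.0

1. amount of target and product in the second phase and crystals together at 20 h, in percent of the starting material charged
2. concentration of target in solution at 20 h, in percent of saturation

- target is meant together with its product in the second phase and crystals
- in the second phase: reagent in the second phase, product in the second phase; everything else is in the first
- charges count per volume of the first phase; a concentration in a rate is the amount of a species over the volume of its own phase; every rate counts per litre of the first phase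
- solid, in amounts per volume of the solution: crystals
- run time (flask): 20 h

    reagent in the reaction phase ⇌ reagent in the second phase, rate k1*([reagent in the reaction phase] - [reagent in the second phase]/K1) per volume of the first phase (K1 = 8.7, k1 = 2.3 h⁻¹)
    target → decomposed product (k2 = 0.20 h⁻¹)
    starting material + reagent in the reaction phase → target (k3 = 2600 M⁻¹ h⁻¹)
    crystals ⇌ target, rate k4*(cs4 - [target]) while solid is left; crystals form when [target] > cs4 (cs4 = 0.38 mM, k4 = 4.2 h⁻¹)
    target ⇌ product in the second phase, rate k5*([target] - [product in the second phase]/K5) per volume of the first phase (K5 = 0.14, k5 = 0.21 h⁻¹)

Reagent crosses out of the second phase and meets starting material, the limiting reagent at 1.30 equiv of reagent. Its use is faster than its crossing, so the crossing is the rate-limiting step, and at the start it feeds target into solution at 6.87 mM h⁻¹. Crystals take up dissolved target with coefficient 4.2 h⁻¹, and decay removes it with constant 0.20 h⁻¹, so dissolved target relaxes at the sum of the two, 4.40 h⁻¹, which is faster than the feed fades, at 0.264 h⁻¹. Dissolved target therefore follows the feed downward, so what we freeze is not its level but its net rate of change, taken as nearly zero (a quasi-steady state), and we neglect its small passage to the second phase.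

Balancing inflow against outflow divides the feed: a share of 4.55%, the decay constant over the sum of decay constant and crystal coefficient, goes to decay. On top of that runs the holding rate, the decay rate without any feed, paid out of the crystals while solid stands: 0.0725 mM h⁻¹.

At the start, then, decay runs at 0.385 mM h⁻¹. The feed slows with the reagent left in the second phase, by a factor of 4.33 by the time the charge of starting material has been fed, and then it stops. That leaves decay slower than at the start by a factor of 5.31. Added up, the fed share costs 4.55% of the charge, however long the feeding takes, and the holding rate costs 7.25% over the run. Our reckoning is therefore 88.2% for the yield and 95.5% of saturation.

The forecast gave 88.3% (from 87% to 89.5%) and 95.5% (from 94.5% to 96.5%), on the ground that “the crystals slowly dissolve to replace decomposition”.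

The simulation gives 88.3% and 95.5%.

At 20.0 h this flask holds 0% of its starting material and 86.2% as crystals, so the feed term is over and the holding rate remains. The neighbouring flask is the same one read at 2.0 d. Its extra 28.0 h at the holding rate cost 10.2% of the charge, which brings 88.3% down to 78.2%. The neighbouring flask, simulated, stands at 78.2%, with 76.1% as crystals.

The constants used here are those of an exercise; the result is computed.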